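The numbers in the tables were computed with made-up constants; scatter was added.

- Which flask ends richer, ochre started cold or grey hot throughout? I reckon it from what one charge of initiator can make.

the same everywhere: starting material 1.4 M; initiator 14 mM

|  | partner | protic impurity | radical scavenger | temperature | remark | time |
|---|---|---|---|---|---|---|
| theta | 1.4 M | 0.70 M | 0.46 mM | 8 °C | run made earlier |  |
| gamma | 1.4 M | 0.70 M | 0.69 mM | 24 °C | run made earlier |  |
| delta | 0.70 M | 0.70 M | 0.92 mM | 8 °C | run made earlier |  |
| ochre | 1.40 M | 0.700 M | 0.92 mM |  | at 0 °C until 2.5 d, from then on at 30 °C | 5.0 d |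
| grey | 1.40 M | 0.700 M | 0.92 mM |  | at 30 °C throughout | 5.0 d |

theta run (percent of the starting material charged)

| time / d | product / % | starting material / % |
|---|---|---|
| 0.625 | 14.5 | 82.9 |
| 1.25 | 22.4 | 76.8 |
| 1.67 | 23.5 | 75.7 |
| 2.50 | 25.1 | 73.6 |
| 3.00 | 27.1 | 72.9 |
| 4.00 | 22.8 | 74.6 |

gamma run (percent of the starting material charged)

| time / h | product / % | starting material / % |
|---|---|---|
| 2.50 | 10.8 | 88.2 |
| 4.00 | 12.7 | 83.1 |
| 6.00 | 14.9 | 84.1 |
| 8.00 | 14.6 | 82.4 |
| 12.0 | 15.6 | 83.0 |
| 20.0 | 14.3 | 83.0 |
| 30.0 | 15.1 | 81.1 |

delta run (percent of the starting material charged)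

| time / d | product / % | starting material / % |
|---|---|---|
| 0.333 | 5.9 | 93.6 |
| 1.04 | 10.5 | 89.0 |
| 1.67 | 11.6 | 87.2 |
| 3.00 | 11.4 | 85.6 |
| 4.00 | 12.8 | 87.2 |

(each reading ± 1 percentage point)

- the winner by amount of product, in percent of the starting material charged; "neither" if no more than 2 percentage points parts them (ochre / grey / neither)
- how much product is there at the end, in percent of the starting material charged: ochre
- how much product is there at the end, in percent of the starting material charged: grey



- My rule is the charge yield: the product one full charge of initiator makes at a given temperature, with the starting material and partner of theta, before the flask stalls. It is a chain length, counted per charge.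
- In the first instants I expect the scavenger to take the first chains. In ochre its charge is far less than the initiator charge, 6.57 % of it, so I leave it out.
- In the middle the chains run. Theta levels off near 25.0 % and gamma near 14.9 %, as readings. Gamma is warmer but also holds more scavenger, 0.69 mM against 0.46 mM, so the two changes are not parted; I put the fall on the warming.
- Delta has half the partner of theta and levels near 11.9 %, half of theta. Delta also has twice the scavenger of theta, so these two changes are not parted either; I read the fall as a chain yield that follows the partner.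
- The first readings, with their scatter, give the rate of approach to each plateau: 1.39 d⁻¹ in theta and 12.4 d⁻¹ in gamma. I take this for the decay of the initiator.
- Stretched on a log scale to 0 °C, that rate is 0.465 d⁻¹, a half-time of 1.49 d.
- At the end, as I read it, the stall is the initiator's decay, and the product stays. The same stretch gives the charge yield at 0 °C, what a full charge makes in the cold: 32.4 %. At 30 °C it gives 12.3 %.
- I expect grey to make that hot yield. By my clock ochre decays 68.7 % of its initiator cold before 2.5 d, and the rest goes hot. So I reckon 26.1 % for ochre, a gap of 14 percentage points against a margin of 2 points. I say ochre.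
- The forecast says neither, with 12.5 % for ochre and 12.5 % for grey. It reads the plateaus as an equilibrium, so that ochre “falls back within hours” once warm. We agree on grey and part on ochre.
- Ochre ends at 25.3 % and grey at 12.3 %, so the winner is ochre. Ochre still holds 25.3 % at 50.0 d, and its initiator stands at 0 % of the charge at 5.00 d. Ochre's end is 78.1 % of the cold charge yield 32.4 %.

    starting material + second chain carrier → by-product + first chain carrier (k = 2.50 × 10⁶ M⁻¹ h⁻¹, Ea = 38.0 kJ mol⁻¹)
    partner + first chain carrier → product + second chain carrier (k = 8.70 × 10⁵ M⁻¹ h⁻¹, Ea = 38.0 kJ mol⁻¹)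
    initiator → 2 initiating radical (k = 0.0220 h⁻¹, Ea = 85.0 kJ mol⁻¹)
    partner + protic impurity → quenched reagent (k = 0.00870 M⁻¹ h⁻¹, Ea = 69.0 kJ mol⁻¹)
    2 second chain carrier → ended chains B (k = 1.10 × 10⁹ M⁻¹ s⁻¹, Ea = 10.0 kJ mol⁻¹)
    starting material + initiating radical → capped initiator + first chain carrier (k = 2.80 × 10⁷ M⁻¹ h⁻¹, Ea = 29.0 kJ mol⁻¹)
    second chain carrier + radical scavenger → ended chains C (k = 2.20 × 10⁷ M⁻¹ s⁻¹, Ea = 12.0 kJ mol⁻¹)
    2 first chain carrier → ended chains A (k = 3.00 × 10⁸ M⁻¹ s⁻¹, Ea = 10.0 kJ mol⁻¹)
    first chain carrier → ended carrier (k = 38000 h⁻¹, Ea = 69.0 kJ mol⁻¹)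
    (constants at 0 °C)

- Second flask: ochre read early, at 30 h, still at 0 °C. By my clock 44.1 % of the initiator has decayed, and that share of 32.4 % gives 14.3 %. The flask gives 15.4 %, with 52 % of the initiator left.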